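**Plan**

1. Labels: ring A = Cs (spiro carbon), Ck (ketone between Cs and Cq), Cq (carbon with Me and prenyl), Cv (enol C–OH), Cz (acyl-bearing carbon), Cw (ketone between Cz and Cs); ring B = Cs, Cx (CH2), Ca and Cb (fusion CH), C7 (CMe–OH), Cy (CH2); ring C = Ca, C3 (CMe–OH), two CH2, Cb.
2. Retrosynthetic cuts, last bond made first: acyl–Cz; Cq–prenyl (as allyl) and Cq–Me; Cs–Cy together with C7–O (one oxidative step from a phenol); aryl–Cx; Ca–Cb of ring C.
3. Enabling feature: Cs lies para to the oxygen-bearing Cv of a phloroglucinol-type ring A, Cy–C7 can be the CH2=C(Me) of an isopropenyl group on Cb, and the C3 and C7 oxygens share one face of ring B, so a carbonate on C3–O can reach a cation at C7.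
4. Forward order: ring C first (magnesium-ene closure of a chloride made from (R)-linalool), the 3,5-dimethoxyphenol ring joined at Cx, ring B by dearomatising spirocyclisation, then ring A is desymmetrised and given Me, prenyl and acyl.
5. Stereochemistry: C3 from (R)-linalool; Ca and Cb from the ene closure (cis to each other and to the magnesium-bound C3 oxygen); C7 by carbonate delivery; Cs by tying C3–O to Cw, the only oxygen-bearing ring A carbon on its face of ring B; Cq by ligand-controlled palladium allylation; the acyl centre from (S)-2-methylbutanoic acid.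

Key step: step 8

Remark: ring A enols and 1,3-diones are written as single tautomers (they interconvert), and organometallic intermediates are written as monomers.

**Route**

Step 1
Reactants: 1 (R)-linalool
Product: 2 (2E,6R)-2,6-dimethylocta-2,7-diene-1,6-diol
Conditions: SeO2 (0.2 equiv), t-BuOOH, salicylic acid (cat.), CH2Cl2, rt
Reagents that add atoms: tert-butyl hydroperoxide, CC(C)(C)OO (oxygen relayed by selenium dioxide, O=[Se]=O)
Why: Selenium dioxide allylic oxidation (ene reaction then 2,3-sigmatropic shift) should hydroxylate the (E)-methyl group of the trisubstituted alkene selectively, the vinyl carbinol being no ene donor, and the carbinol centre (later C3) is not touched.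

Step 2
Reactants: 2 (2E,6R)-2,6-dimethylocta-2,7-diene-1,6-diol
Product: 3 (3R,6E)-8-chloro-3,7-dimethylocta-1,6-dien-3-ol
Conditions: MsCl, LiCl, 2,4,6-collidine, DMF, 0 °C
Reagents that add atoms: lithium chloride, [Li+].[Cl-]; methanesulfonyl chloride, CS(=O)(=O)Cl (activator and second chloride source)
Why: Mesylation of the primary allylic alcohol with in situ SN2 displacement by chloride should give the primary (E)-allylic chloride, the tertiary carbinol being too hindered to be sulfonylated at 0 °C, and no stereocentre is involved.

Step 3
Reactants: 4 3,5-dimethoxyphenol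
Product: 5 (3,5-dimethoxyphenoxy)tri(propan-2-yl)silane
Conditions: TIPSCl, imidazole, DMF, rt
Reagents that add atoms: chlorotri(propan-2-yl)silane, CC(C)[Si](Cl)(C(C)C)C(C)C
Why: Silylation of the phenol with a chlorosilane and imidazole is routine, and the bulky triisopropylsilyl ether is chosen because it survives butyllithium, the organozinc coupling and the potassium amide of step 6 and directs lithiation poorly.

Step 4
Reactants: 5 (3,5-dimethoxyphenoxy)tri(propan-2-yl)silane
Product: 7 (4-iodo-3,5-dimethoxyphenoxy)tri(propan-2-yl)silane, via aryllithium 6 (not isolated)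
Conditions: n-BuLi, THF, 0 °C to rt; then I2, −78 °C to rt
Reagents that add atoms: iodine, II
Why: Directed ortho-lithiation should take place at the carbon flanked by both methoxy groups (cooperative coordination, the hindered silyloxy group being a poor director), and iodine quench of the aryllithium gives the aryl iodide.

Step 5
Reactants: 3 (3R,6E)-8-chloro-3,7-dimethylocta-1,6-dien-3-ol; 7 (4-iodo-3,5-dimethoxyphenoxy)tri(propan-2-yl)silane
Product: 12 (1R,2S,3S)-2-{[2,6-dimethoxy-4-(triisopropylsilyloxy)phenyl]methyl}-1-methyl-3-(prop-1-en-2-yl)cyclopentan-1-ol (all-cis), via chloromagnesium alkoxide 8 (not isolated), via allylmagnesium chloride 9 (not isolated), via cyclopentylmethylmagnesium chloride 10 (not isolated), via alkylzinc chloride 11 (not isolated)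
Conditions: i-PrMgCl (1.0 equiv), THF, −78 °C; Mg powder (activated), THF, −60 °C then 60 °C; ZnCl2, 0 °C; 7, Pd(OAc)2 (cat.), SPhos, THF, 50 °C; aq. NH4Cl
Reagents that add atoms: none
Why: After the carbinol is placed on magnesium and the allylic Grignard reagent is formed, an intramolecular magnesium-ene reaction (the tether-bearing allyl terminus bonds to the internal vinyl carbon while magnesium moves to the terminal one, Cx) should close ring C with Ca–CH2Mg and Cb–isopropenyl cis, as the cyclic six-centre transfer demands, and with both cis to the C3 oxygen because the allyl group is delivered from a magnesium held by that alkoxide (the pattern of hydroxyl-assisted allylmagnesiation of allylic alcohols), and transmetalation to zinc followed by Negishi coupling then joins Cx to the aryl iodide.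

Step 6
Reactants: 12 the all-cis cyclopentanol; 13 di-tert-butyl dicarbonate
Product: 14 tert-butyl (1R,2S,3S)-2-{[2,6-dimethoxy-4-(triisopropylsilyloxy)phenyl]methyl}-1-methyl-3-(prop-1-en-2-yl)cyclopentyl carbonate
Conditions: KN(SiMe3)2, THF, −78 °C; then 13, −78 to 0 °C
Reagents that add atoms: none
Why: Acylation of the potassium alkoxide of the hindered tertiary alcohol by the dicarbonate (O-Boc formation) should give the mixed carbonate, with the aryl silyl ether inert at low temperature and no stereocentre affected.

Step 7
Reactants: 14 the silyl-protected carbonate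
Product: 15 tert-butyl (1R,2S,3S)-2-[(4-hydroxy-2,6-dimethoxyphenyl)methyl]-1-methyl-3-(prop-1-en-2-yl)cyclopentyl carbonate
Conditions: Bu4NF, AcOH, THF, 0 °C
Reagents that add atoms: none
Why: Fluoride-mediated desilylation of the aryl silyl ether, buffered with acetic acid so that neither phenoxide nor basic fluoride attacks the carbonate, should free the phenol needed for the oxidation.

Step 8
Reactants: 15 the phenol carbonate
Product: 16 spirodienone cyclic carbonate: 3,5-dimethoxycyclohexa-2,5-dien-1-one whose C4 is Cs of the cis-fused ring B/ring C bicycle, with C3–O and C7–O (cis on ring B) joined as a seven-membered carbonate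
Conditions: PhI(OAc)2 (1.1 equiv), (CF3)2CHOH, 0 °C
Reagents that add atoms: none
Why: Proposed new method: exchange of the phenol onto trivalent iodine and loss of iodobenzene should give a phenoxenium ion whose para carbon (Cs), kept symmetric by the two flanking methoxy groups, is attacked by the CH2 terminus of the isopropenyl group to form Cs–Cy, and the tertiary C7 cation so produced is trapped by the carbonyl oxygen of the C3 tert-butyl carbonate with loss of 2-methylpropene. The closest known reactions are hypervalent-iodine dearomatising ipso-cyclisations of para-alkylphenols by alkene nucleophiles and the capture of tertiary cations by tert-butyl carbonates (as in halocarbonate cyclisations); joining the two in one cascade is what is new. Ring B closes in a six-membered endo mode at the alkene with Markovnikov polarity, the five-membered alternative requiring a primary cation, and the temporary dioxepanone closes by oxygen attack in a seven-membered ring that the all-cis cyclopentane holds in place. The only new stereocentre, C7, is set by the tether, because oxygen can arrive only on the face of ring B on which C3 stands, which gives the cis relation of the two tertiary oxygens; Ca and Cb are carried in as cis and Cs is not yet stereogenic. The step needs ipso attack rather than ortho attack and carbonate capture rather than proton loss or solvent capture; the first is secured by the tether length (the ortho carbons cannot be reached) and the non-nucleophilic solvent, the second by the carbonate carbonyl sitting next to C7 on the concave face.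

Step 9
Reactants: 16 the spirodienone cyclic carbonate
Product: 18 cyclic enol ether in which the C3 oxygen has replaced the methoxy group on Cw (six-membered ring O–C3–Ca–Cx–Cs–Cw; Ck keeps OMe; C7–OH free), via diol dienone 17 (not isolated)
Conditions: NaOMe (0.5 equiv), MeOH, 45 °C; then PhMe, 90 °C with removal of MeOH
Reagents that add atoms: none
Why: Methoxide-catalysed transesterification should free the diol, whose C3 alkoxide then replaces the methoxy group on Cw by conjugate addition–elimination (a vinylogous transesterification driven by removal of methanol), and this fixes Cs because both tertiary oxygens stand on the ring B face that carries Cw, so neither can reach Ck, the six-membered bridge from C3–O being the one expected under these equilibrating conditions (a five-membered bridge from C7–O would force the axial C3 against it and would in any case mark the same carbon).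

Step 10
Reactants: 18 the cyclic enol ether
Product: 19 vinylogous acid: 18 with OH in place of OMe on Ck
Conditions: LiCl, DMSO, 110 °C; then dilute HCl to pH 4
Reagents that add atoms: none
Why: Chloride should demethylate the remaining vinylogous methyl ester by SN2 attack at the methyl group (nucleophilic dealkylation of an enol methyl ether), a path that is closed to the tertiary C3–O–Cw ether.

Step 11
Reactants: 19 the vinylogous acid
Product: 20 the Cq-methyl derivative of 19
Conditions: NaOMe (1.05 equiv), MeI (1.1 equiv), MeOH, 0 °C to rt
Reagents that add atoms: iodomethane, CI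
Why: C-alkylation of the cyclic 1,3-dicarbonyl enolate in a protic solvent should occur at Cq, the carbon between the two free oxygens, while Cz is locked in the enol ether and any O-methylated material (18 or its enol-ether isomer) can be returned through step 10; Cq is not yet a fixed stereocentre.

Step 12
Reactants: 20 the Cq-methyl vinylogous acid
Product: 21 Cq-allyl-Cq-methyl dione (ketones at Cv and Ck) with the C3–O–Cw enol ether intact (allyl on the ring A face syn to Cy; methyl syn to Cx)
Conditions: allyl acetate, [Pd(C3H5)Cl]2 (2.5 mol%), (R,R)-DACH-phenyl Trost ligand, Et3N, CH2Cl2, 0 °C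
Reagents that add atoms: allyl acetate, C=CCOC(C)=O
Why: Palladium-catalysed asymmetric allylic alkylation (Tsuji–Trost type) of the 2-methyl-1,3-dicarbonyl enolate should create the quaternary Cq, and since the substrate offers little facial bias there (both flanking groups on Cs are CH2) the chiral ligand is relied on to place allyl syn to Cy, the (R,R) ligand being the enantiomer indicated by the flap-and-wall model with the spiro flank under the open quadrant and the (S,S) ligand the immediate cross-check, while reversible O-allylation funnels to the C-allyl product.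

Step 13
Reactants: 21 the Cq-allyl compound
Product: 22 Cq-prenyl analogue of 21
Conditions: 2-methylbut-2-ene (excess), second-generation Grubbs catalyst RuCl2(=CHPh)(PCy3)(H2IMes) (5 mol%), CH2Cl2, 40 °C
Reagents that add atoms: 2-methylbut-2-ene, CC=C(C)C
Why: Olefin cross-metathesis with 2-methylbut-2-ene should convert the terminal allyl group into prenyl, the conjugated tri- and tetrasubstituted double bonds of ring A being inert, and no stereocentre is touched.

Step 14
Reactants: 22 the Cq-prenyl compound
Product: 23 de-acyl derivative of the target: free C3–OH and C7–OH; Cv/Cw 1,3-dione (enol form); Cz unsubstituted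
Conditions: LiOH, dioxane/H2O, 70 °C; then cold dilute HCl to pH 5, used at once
Reagents that add atoms: lithium hydroxide, [Li+].[OH-]
Why: Hydroxide should add to Cw and expel the C3 alkoxide (conjugate addition–elimination, hydrolysis of a vinylogous ester), the resulting 1,3-diketone enolate being inert to re-closure and to further attack, while Ck is shielded from retro-Claisen cleavage by its two quaternary neighbours.

Step 15
Reactants: 23 de-acyl derivative of the target; 24 (S)-2-methylbutanoic acid
Product: 25 target
Conditions: 24, DCC, CH2Cl2, 0 °C; then 23, DMAP (1.2 equiv), rt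
Reagents that add atoms: none
Why: Steglich-type O-acylation of the enol followed by the DMAP-mediated O-to-C acyl shift should give the 2-acyl-1,3-dione at Cz, the only enolisable ring carbon left, and the acyl stereocentre comes unchanged from 24, which preactivation at 0 °C and the weakly basic medium are meant to preserve.

**Compound list**

1 | (R)-linalool, (3R)-3,7-dimethylocta-1,6-dien-3-ol | CC(C)=CCC[C@@](C=C)(C)O | starting material
2 | (2E,6R)-2,6-dimethylocta-2,7-diene-1,6-diol | OC/C(C)=C/CC[C@@](C=C)(C)O | intermediate
3 | (3R,6E)-8-chloro-3,7-dimethylocta-1,6-dien-3-ol | ClC/C(C)=C/CC[C@@](C=C)(C)O | intermediate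
4 | 3,5-dimethoxyphenol | COc1cc(O)cc(OC)c1 | starting material
5 | (3,5-dimethoxyphenoxy)tri(propan-2-yl)silane | COc1cc(O[Si](C(C)C)(C(C)C)C(C)C)cc(OC)c1 | intermediate
6 | [2,6-dimethoxy-4-(triisopropylsilyloxy)phenyl]lithium (not isolated) | COc1cc(O[Si](C(C)C)(C(C)C)C(C)C)cc(OC)c1[Li] | intermediate
7 | (4-iodo-3,5-dimethoxyphenoxy)tri(propan-2-yl)silane | COc1cc(O[Si](C(C)C)(C(C)C)C(C)C)cc(OC)c1I | intermediate
8 | chloromagnesium alkoxide of 3 (not isolated) | ClC/C(C)=C/CC[C@@](C=C)(C)O[Mg]Cl | intermediate
9 | allylmagnesium chloride from 8 (not isolated, allyl geometry mobile) | Cl[Mg]CC(C)=CCC[C@@](C=C)(C)O[Mg]Cl | intermediate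
10 | all-cis cyclopentylmethylmagnesium chloride, C3 oxygen on magnesium (not isolated) | Cl[Mg]C[C@H]1[C@H](CC[C@@]1(C)O[Mg]Cl)C(C)=C | intermediate
11 | all-cis cyclopentylmethylzinc chloride (not isolated) | Cl[Zn]C[C@H]1[C@H](CC[C@@]1(C)O[Mg]Cl)C(C)=C | intermediate
12 | (1R,2S,3S)-2-{[2,6-dimethoxy-4-(triisopropylsilyloxy)phenyl]methyl}-1-methyl-3-(prop-1-en-2-yl)cyclopentan-1-ol | COc1cc(O[Si](C(C)C)(C(C)C)C(C)C)cc(OC)c1C[C@H]1[C@H](CC[C@@]1(C)O)C(C)=C | intermediate
13 | di-tert-butyl dicarbonate | CC(C)(C)OC(=O)OC(=O)OC(C)(C)C | starting material
14 | tert-butyl (1R,2S,3S)-2-{[2,6-dimethoxy-4-(triisopropylsilyloxy)phenyl]methyl}-1-methyl-3-(prop-1-en-2-yl)cyclopentyl carbonate | COc1cc(O[Si](C(C)C)(C(C)C)C(C)C)cc(OC)c1C[C@H]1[C@H](CC[C@@]1(C)OC(=O)OC(C)(C)C)C(C)=C | intermediate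
15 | tert-butyl (1R,2S,3S)-2-[(4-hydroxy-2,6-dimethoxyphenyl)methyl]-1-methyl-3-(prop-1-en-2-yl)cyclopentyl carbonate | COc1cc(O)cc(OC)c1C[C@H]1[C@H](CC[C@@]1(C)OC(=O)OC(C)(C)C)C(C)=C | intermediate
16 | spiro 3,5-dimethoxycyclohexa-2,5-dienone on the cis-fused ring B/ring C bicycle, C3–O and C7–O as cyclic carbonate | COC1=CC(=O)C=C(OC)C12C[C@H]3[C@H](CC[C@@]3(C)OC(=O)O4)[C@@]4(C)C2 | intermediate
17 | spiro 3,5-dimethoxydienone with free C3–OH and C7–OH (not isolated) | COC1=CC(=O)C=C(OC)C12C[C@H]3[C@H](CC[C@@]3(C)O)[C@](C)(O)C2 | intermediate
18 | cyclic enol ether C3–O–Cw, OMe on Ck, C7–OH free | COC1=CC(=O)C=C2O[C@]3(C)CC[C@H]4[C@@H]3C[C@@]12C[C@@]4(C)O | intermediate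
19 | vinylogous acid: 18 with OH on Ck | OC1=CC(=O)C=C2O[C@]3(C)CC[C@H]4[C@@H]3C[C@@]12C[C@@]4(C)O | intermediate
20 | 19 with methyl on Cq | OC1=C(C)C(=O)C=C2O[C@]3(C)CC[C@H]4[C@@H]3C[C@@]12C[C@@]4(C)O | intermediate
21 | Cq-allyl-Cq-methyl dione (ketones at Cv and Ck), C3–O–Cw enol ether | O=C1[C@](C)(CC=C)C(=O)C=C2O[C@]3(C)CC[C@H]4[C@@H]3C[C@@]12C[C@@]4(C)O | intermediate
22 | Cq-prenyl-Cq-methyl dione (ketones at Cv and Ck), C3–O–Cw enol ether | O=C1[C@](C)(CC=C(C)C)C(=O)C=C2O[C@]3(C)CC[C@H]4[C@@H]3C[C@@]12C[C@@]4(C)O | intermediate
23 | de-acyl derivative of the target (diol, Cv/Cw dione as enol) | C1=C(O)[C@@](C)(CC=C(C)C)C(=O)[C@]2(C[C@H]3[C@H](CC[C@@]3(C)O)[C@](C)(O)C2)C1=O | intermediate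
24 | (S)-2-methylbutanoic acid | CC[C@H](C)C(O)=O | starting material
25 | target | CC[C@H](C)C(=O)C1=C(O)[C@@](C)(CC=C(C)C)C(=O)[C@]2(C[C@H]3[C@H](CC[C@@]3(C)O)[C@](C)(O)C2)C1=O | target

**Step count and risks**

Total steps: 15. Longest linear sequence: 13 steps (1, 2 and 5 to 15); steps 3 and 4 form the short aryl branch.

Steps most likely to fail:

1. Step 8 (proposed new method). The C7 cation may lose a proton or be captured by acetate or solvent before the carbonate closes, the phenoxenium ion may be intercepted at an ortho carbon, or the carbonate may be solvolysed in the acidic fluoroalcohol. The fallback uses known reactions, sets out from 14 and returns at 16. The isopropenyl methyl group of 14 is hydroxylated with SeO2 and t-BuOOH to the allylic alcohol F1, which methyl chloroformate and pyridine convert into the allylic methyl carbonate F2. Bu4NF buffered with AcOH then frees the phenol F3. With Pd2(dba)3 and PPh3 in CH2Cl2, zerovalent palladium ionises the carbonate and the para carbon of the phenoxide closes ring B on the symmetric 2-substituted allyl unit (intramolecular dearomatising allylic alkylation of a phenol), giving the exo-methylene spirodienone F4 with the C3 tert-butyl carbonate intact. Markovnikov hydrofunctionalisation by hydrogen-atom transfer with radical–polar crossover (cobalt salen complex Co(C16H14N2O2), 1-fluoro-2,4,6-trimethylpyridinium tetrafluoroborate, PhSiH3), known for tert-butyl esters and carbamates as internal oxygen nucleophiles, then turns the C7 methylene into the C7 methyl carbinol carbon, captured from the C3 face by the carbonate with loss of 2-methylpropene to give 16.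

2. Step 5. Wurtz-type dimerisation may consume the allylic chloride on the magnesium surface, the ene closure may proceed through an allylmagnesium that is not bound to the C3 alkoxide (which would erode the all-cis relation), and transmetalation of the β-branched alkylzinc onto the di-ortho-methoxy arylpalladium may stall. The fallback sets out from 3 and returns at 12. Treating 3 with Et2Zn and catalytic Pd(PPh3)4 forms the ethylzinc alkoxide and, through a palladium allyl complex, the allylzinc F5, in which oxygen and the allyl group can sit on the same zinc. The zinc-ene closure gives the cyclised organozinc F6, and iodine converts it into the all-cis iodomethyl cyclopentanol F7, which can be purified and its configuration checked. Zinc dust with LiCl in THF then inserts into F7 to give the alkylzinc iodide F8, and Negishi coupling of F8 with 7 (Pd(OAc)2, SPhos) gives 12.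

3. Step 12. The ligand may fail to override whatever small bias the substrate has, so that both Cq epimers form, or O-allylation may persist. The fallback sets out from 20 and returns at 21. Allyl chloroformate and Et3N convert 20 into the allyl enol carbonate F9. Decarboxylative allylation with Pd2(dba)3 and t-Bu-PHOX (used as whichever enantiomer the first run shows to place allyl syn to Cy) then forms the Cq–allyl bond within a palladium enolate ion pair, a mode of stereoinduction different from the outer-sphere alkylation of step 12.

**Further compounds**

F1 | step 8 | 14 with the isopropenyl methyl oxidised to CH2OH (allylic alcohol) | COc1cc(O[Si](C(C)C)(C(C)C)C(C)C)cc(OC)c1C[C@H]1[C@H](CC[C@@]1(C)OC(=O)OC(C)(C)C)C(=C)CO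
F2 | step 8 | allylic methyl carbonate of F1 | COc1cc(O[Si](C(C)C)(C(C)C)C(C)C)cc(OC)c1C[C@H]1[C@H](CC[C@@]1(C)OC(=O)OC(C)(C)C)C(=C)COC(=O)OC
F3 | step 8 | free phenol from F2 | COc1cc(O)cc(OC)c1C[C@H]1[C@H](CC[C@@]1(C)OC(=O)OC(C)(C)C)C(=C)COC(=O)OC
F4 | step 8 | spiro 3,5-dimethoxydienone with exocyclic methylene at C7 and tert-butyl carbonate on C3–O | COC1=CC(=O)C=C(OC)C12C[C@H]3[C@H](CC[C@@]3(C)OC(=O)OC(C)(C)C)C(=C)C2
F5 | step 5 | allyl(ethyl)zinc with ethylzinc alkoxide from 3 (not isolated) | CC[Zn]CC(C)=CCC[C@@](C=C)(C)O[Zn]CC
F6 | step 5 | all-cis cyclopentylmethyl(ethyl)zinc with ethylzinc alkoxide (not isolated) | CC[Zn]C[C@H]1[C@H](CC[C@@]1(C)O[Zn]CC)C(C)=C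
F7 | step 5 | all-cis 2-(iodomethyl)-1-methyl-3-(prop-1-en-2-yl)cyclopentan-1-ol | IC[C@H]1[C@H](CC[C@@]1(C)O)C(C)=C
F8 | step 5 | all-cis cyclopentylmethylzinc iodide from F7 (not isolated) | I[Zn]C[C@H]1[C@H](CC[C@@]1(C)O)C(C)=C
F9 | step 12 | allyl enol carbonate of 20 (carbonate on the Ck oxygen) | C=CCOC(=O)OC1=C(C)C(=O)C=C2O[C@]3(C)CC[C@H]4[C@@H]3C[C@@]12C[C@@]4(C)O
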